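The route rests on disconnecting the C5–C6 bond of ring B, the cyclohexanone ring. Its C7 carbonyl, C6 methylene and isopropenyl-bearing C5 are arranged as a ketone with a γ,δ-alkene, exactly what a Claisen rearrangement leaves behind. The precursor is therefore a benzo-fused eight-membered 2-methylene cyclic enol ether in which the arene (C8, C9) ties the vinyl ether carbon C7 to the quaternary C10 and a (Z)-trisubstituted ring alkene carries C5. One thermal [3,3] shift contracts this ring to ring B, forms C5–C6, sets C5 under the control of C10, and reveals the C7 ketone and the isopropenyl group together. C10 is set earlier by an aromatic Claisen chirality transfer.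

Key step: step 15

Remark on the chemistry: atom labels are C1–C3 for the acid chain, C5 for the isopropenyl-bearing CH, C6 for the ring CH2, C7 for the ketone carbon, C8 and C9 for the arene carbons bonded to C7 and C10, C10 for the quaternary carbon, and C11 (OH), C12 (OMe), C13 (isopropyl), C14 (OH) for the remaining arene carbons from C9 round to C8. The target SMILES is read as (5S,10S), with isopropenyl cis to the C10 methyl, and the key step is assumed to favour this diastereomer.

Step 1
Reactants: 1 1,3-dimethoxybenzene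
Product: 3 2-(2,6-dimethoxyphenyl)propan-2-ol, via 2,6-dimethoxyphenyllithium 2 (not isolated)
Conditions: n-BuLi, THF, 0 °C → rt; acetone, −78 °C → rt; H2O
Reagents that add atoms: acetone CC(C)=O
Why: Directed ortho-metalation removes the proton between the two methoxy groups and the aryllithium adds 1,2 to acetone.

Step 2
Reactants: 3 2-(2,6-dimethoxyphenyl)propan-2-ol
Product: 4 1,3-dimethoxy-2-(propan-2-yl)benzene
Conditions: Et3SiH, CF3CO2H, CH2Cl2, 0 °C → rt
Reagents that add atoms: none
Why: Ionic hydrogenation: the acid ionises the tertiary benzylic alcohol and the silane delivers hydride to the stabilised cation.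

Step 3
Reactants: 4 1,3-dimethoxy-2-(propan-2-yl)benzene
Product: 5 1,5-dibromo-2,4-dimethoxy-3-(propan-2-yl)benzene
Conditions: NBS (2.1 equiv), MeCN, 0 °C → rt, dark
Reagents that add atoms: N-bromosuccinimide O=C1CCC(=O)N1Br
Why: Electrophilic aromatic bromination: both open positions are ortho to one methoxy group and para to the other, so two equivalents give the symmetric dibromide (future C8 and C11) with no regiochemical choice.

Step 4
Reactants: 5 1,5-dibromo-2,4-dimethoxy-3-(propan-2-yl)benzene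
Product: 8 5-bromo-2,4-dimethoxy-3-(propan-2-yl)phenol, via aryllithium 6 (not isolated), via aryl dimethyl boronate 7 (not isolated)
Conditions: n-BuLi (1.0 equiv), THF, −78 °C; B(OMe)3, −78 °C → rt; AcOH, 30% aq. H2O2, 0 °C → rt
Reagents that add atoms: hydrogen peroxide OO
Why: Bromine–lithium exchange on a symmetric dibromide (either bromine gives the same aryllithium), borylation and peroxide oxidation of the arylboronate give the phenol, leaving bromine at the future C8 and hydrogen at the future C9.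

Step 5
Reactants: 9 pent-4-yn-1-ol
Product: 10 tert-butyl(dimethyl)(pent-4-yn-1-yloxy)silane
Conditions: t-BuMe2SiCl, imidazole, CH2Cl2, rt
Reagents that add atoms: tert-butyldimethylsilyl chloride CC(C)(C)[Si](C)(C)Cl
Why: Standard imidazole-promoted silylation of a primary alcohol.

Step 6
Reactants: 10 tert-butyl(dimethyl)(pent-4-yn-1-yloxy)silane
Product: 13 rac-(3E)-7-{[tert-butyl(dimethyl)silyl]oxy}-4-methylhept-3-en-2-ol, via alkenyldimethylalane 11 (not isolated), via lithium alkenylaluminate 12 (not isolated)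
Conditions: Me3Al (2 equiv), Cp2ZrCl2 (20 mol %), CH2Cl2, 0 °C → rt; volatiles removed; n-BuLi, THF–hexane, −78 °C; CH3CHO, −78 → 0 °C; H2O
Reagents that add atoms: trimethylaluminium C[Al](C)C; acetaldehyde CC=O
Why: Negishi zirconium-catalysed carboalumination adds methyl and aluminium syn with methyl on the internal carbon, and the derived aluminate adds to acetaldehyde with retention of the (E)-alkene geometry; the carbinol centre forms racemic.

Step 7
Reactants: 13 rac-(3E)-7-{[tert-butyl(dimethyl)silyl]oxy}-4-methylhept-3-en-2-ol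
Product: 14 (2S,3E)-7-{[tert-butyl(dimethyl)silyl]oxy}-4-methylhept-3-en-2-ol
Conditions: Novozym 435 (immobilised Candida antarctica lipase B), vinyl acetate, hexane, 30 °C, run to about 55% conversion
Reagents that add atoms: none
Why: Lipase kinetic resolution: the enzyme acetylates the (R)-methyl carbinol preferentially (Kazlauskas rule), so the unreacted (S)-alcohol should be left enantiopure once conversion passes one half.

Step 8
Reactants: 8 5-bromo-2,4-dimethoxy-3-(propan-2-yl)phenol; 14 (2S,3E)-7-{[tert-butyl(dimethyl)silyl]oxy}-4-methylhept-3-en-2-ol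
Product: 15 1-bromo-5-{[(2R,3E)-7-{[tert-butyl(dimethyl)silyl]oxy}-4-methylhept-3-en-2-yl]oxy}-2,4-dimethoxy-3-(propan-2-yl)benzene
Conditions: PPh3, DIAD, toluene, 0 °C → rt
Reagents that add atoms: none
Why: Mitsunobu etherification: the phenol displaces the activated secondary allylic alcohol by SN2 with inversion, turning the (S)-alcohol into the (R)-aryl ether, and the cold non-polar medium limits ionisation and SN2' attack.

Step 9
Reactants: 15 1-bromo-5-{[(2R,3E)-7-{[tert-butyl(dimethyl)silyl]oxy}-4-methylhept-3-en-2-yl]oxy}-2,4-dimethoxy-3-(propan-2-yl)benzene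
Product: 16 3-bromo-2-[(2E,4S)-7-{[tert-butyl(dimethyl)silyl]oxy}-4-methylhept-2-en-4-yl]-4,6-dimethoxy-5-(propan-2-yl)phenol
Conditions: PhNEt2, 180 °C, sealed tube, argon
Reagents that add atoms: none
Why: Aromatic Claisen rearrangement: a chair-like suprafacial [3,3] shift to the only ortho carbon bearing hydrogen, then tautomerisation, should carry the (R) carbinol configuration across the (E)-alkene to (S)-C10 with the carbinol methyl equatorial, which also gives the (E)-propenyl group.

Step 10
Reactants: 16 3-bromo-2-[(2E,4S)-7-{[tert-butyl(dimethyl)silyl]oxy}-4-methylhept-2-en-4-yl]-4,6-dimethoxy-5-(propan-2-yl)phenol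
Product: 17 1-bromo-2-[(2E,4S)-7-{[tert-butyl(dimethyl)silyl]oxy}-4-methylhept-2-en-4-yl]-3,4,6-trimethoxy-5-(propan-2-yl)benzene
Conditions: MeI, K2CO3, DMF, rt
Reagents that add atoms: iodomethane CI
Why: Williamson O-methylation of the phenoxide, which tolerates the flanking quaternary carbon because the electrophile is small.

Step 11
Reactants: 17 1-bromo-2-[(2E,4S)-7-{[tert-butyl(dimethyl)silyl]oxy}-4-methylhept-2-en-4-yl]-3,4,6-trimethoxy-5-(propan-2-yl)benzene
Product: 19 2-[(2E,4S)-7-{[tert-butyl(dimethyl)silyl]oxy}-4-methylhept-2-en-4-yl]-3,4,6-trimethoxy-5-(propan-2-yl)benzoic acid, via aryllithium 18 (not isolated)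
Conditions: t-BuLi (2.1 equiv), THF, −78 °C; CO2 (g); dilute aq. HCl to pH 3, 0 °C
Reagents that add atoms: carbon dioxide O=C=O
Why: Bromine–lithium exchange followed by carboxylation of the aryllithium installs C7 at C8; the bromine was placed before any alkene was present, so no electrophilic halogenation is needed here.

Step 12
Reactants: 19 2-[(2E,4S)-7-{[tert-butyl(dimethyl)silyl]oxy}-4-methylhept-2-en-4-yl]-3,4,6-trimethoxy-5-(propan-2-yl)benzoic acid
Product: 20 2-methylprop-2-en-1-yl 2-[(2E,4S)-7-{[tert-butyl(dimethyl)silyl]oxy}-4-methylhept-2-en-4-yl]-3,4,6-trimethoxy-5-(propan-2-yl)benzoate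
Conditions: 3-chloro-2-methylprop-1-ene, K2CO3, NaI (cat.), DMF, 50 °C
Reagents that add atoms: 3-chloro-2-methylprop-1-ene C=C(C)CCl
Why: Carboxylate SN2 alkylation forms the ester at the alkyl carbon and so avoids acyl substitution at the doubly ortho-substituted benzoic acid.

Step 13
Reactants: 20 2-methylprop-2-en-1-yl 2-[(2E,4S)-7-{[tert-butyl(dimethyl)silyl]oxy}-4-methylhept-2-en-4-yl]-3,4,6-trimethoxy-5-(propan-2-yl)benzoate
Product: 21 (4Z,6S)-6-(3-{[tert-butyl(dimethyl)silyl]oxy}propyl)-7,8,10-trimethoxy-4,6-dimethyl-9-(propan-2-yl)-3,6-dihydro-1H-2-benzoxocin-1-one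
Conditions: second-generation Grubbs catalyst (H2IMes)(PCy3)Cl2Ru=CHPh (10 mol %), toluene (2 mM), 90 °C, argon sparge
Reagents that add atoms: none
Why: Ring-closing olefin metathesis with loss of propene: the ortho-fused arene and the quaternary C10 hold the two alkenes close, and the eight-membered ring can only hold the (Z)-trisubstituted C4=C5 alkene.

Step 14
Reactants: 21 (4Z,6S)-6-(3-{[tert-butyl(dimethyl)silyl]oxy}propyl)-7,8,10-trimethoxy-4,6-dimethyl-9-(propan-2-yl)-3,6-dihydro-1H-2-benzoxocin-1-one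
Product: 22 tert-butyl(dimethyl){3-[(4Z,6S)-7,8,10-trimethoxy-4,6-dimethyl-1-methylidene-9-(propan-2-yl)-3,6-dihydro-1H-2-benzoxocin-6-yl]propoxy}silane
Conditions: Cp2Ti(μ-Cl)(μ-CH2)AlMe2 (1.5 equiv), pyridine (cat.), THF–toluene, −40 °C → rt; aq. NaOH, −10 °C; filtration through basic Al2O3; used crude
Reagents that add atoms: Cp2Ti(μ-Cl)(μ-CH2)AlMe2 C[Al-]1(C)C[Ti](C2C=CC=C2)(C2C=CC=C2)[Cl+]1
Why: Titanium methylidene olefination of the lactone carbonyl (oxatitanacyclobutane formation and cycloreversion) is non-basic and compact enough for the hindered ester, and the aluminium residues are removed before any heating.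

Step 15
Reactants: 22 tert-butyl(dimethyl){3-[(4Z,6S)-7,8,10-trimethoxy-4,6-dimethyl-1-methylidene-9-(propan-2-yl)-3,6-dihydro-1H-2-benzoxocin-6-yl]propoxy}silane
Product: 23 (3S,4S)-4-(3-{[tert-butyl(dimethyl)silyl]oxy}propyl)-5,6,8-trimethoxy-4-methyl-7-(propan-2-yl)-3-(prop-1-en-2-yl)-3,4-dihydronaphthalen-1(2H)-one
Conditions: toluene (0.01 M), Et3N (5 mol %), 110–140 °C, sealed base-washed tube, argon
Reagents that add atoms: none
Why: On heating, the allyl vinyl ether held inside the eight-membered ring (C6=C7–O–CH2–C4=C5) should undergo a concerted [3,3] sigmatropic shift in which C6 bonds to C5 while the allylic O–CH2 bond breaks, so the ether oxygen becomes the C7 carbonyl and C4 with its methyl and former O–CH2 carbon becomes the isopropenyl group. The closest known reaction type is the Claisen ring contraction of 2-methylene oxacycles made by titanium methylenation of unsaturated lactones. Ring B closes by transannular C5–C6 bond formation (eight-membered ether to six-membered ketone) through a six-atom pericyclic array that shares C5, C6 and C7 with the forming carbocycle, a bicyclo[3.3.1]-like transition state that the ortho-fused arene and the (Z)-alkene pre-organise. The new C5 stereocentre is controlled by C10: the O–CH2–C4 bridge must pass over one face of the forming ring, the C10 substituent on that face lies gauche to C4 and close to the C11 methoxy group, so the methyl group should take that place and the longer silyloxypropyl arm the open face, which puts isopropenyl cis to methyl, (5S) from (10S). The step needs this facial selectivity, which is expected to be moderate with the minor C5 epimer removed by chromatography, and needs the concerted path to outrun ionisation or hydrolysis of the acid-sensitive enol ether, which the amine-buffered, aluminium-free medium secures; C5 cannot epimerise afterwards.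

Step 16
Reactants: 23 (3S,4S)-4-(3-{[tert-butyl(dimethyl)silyl]oxy}propyl)-5,6,8-trimethoxy-4-methyl-7-(propan-2-yl)-3-(prop-1-en-2-yl)-3,4-dihydronaphthalen-1(2H)-one
Product: 24 (3S,4S)-4-(3-hydroxypropyl)-5,6,8-trimethoxy-4-methyl-7-(propan-2-yl)-3-(prop-1-en-2-yl)-3,4-dihydronaphthalen-1(2H)-one
Conditions: Bu4NF, AcOH (buffer), THF, 0 °C → rt
Reagents that add atoms: none
Why: Fluoride-mediated cleavage of the silyl ether; the buffered medium leaves the ketone, the isopropenyl group and the non-epimerisable C5 untouched.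

Step 17
Reactants: 24 (3S,4S)-4-(3-hydroxypropyl)-5,6,8-trimethoxy-4-methyl-7-(propan-2-yl)-3-(prop-1-en-2-yl)-3,4-dihydronaphthalen-1(2H)-one
Product: 26 3-[(1S,2S)-5,7,8-trimethoxy-1-methyl-4-oxo-6-(propan-2-yl)-2-(prop-1-en-2-yl)-1,2,3,4-tetrahydronaphthalen-1-yl]propanoic acid, via aldehyde 25 (not isolated)
Conditions: TEMPO (20 mol %), PhI(OAc)2 (2.2 equiv), MeCN–H2O (1:1), rt
Reagents that add atoms: water O
Why: Oxoammonium (TEMPO) oxidation of the primary alcohol to the aldehyde and, through its hydrate, to the acid, under conditions that spare the 1,1-disubstituted alkene and the fully substituted arene.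

Step 18
Reactants: 26 3-[(1S,2S)-5,7,8-trimethoxy-1-methyl-4-oxo-6-(propan-2-yl)-2-(prop-1-en-2-yl)-1,2,3,4-tetrahydronaphthalen-1-yl]propanoic acid
Product: 27 3-[(1S,2S)-7-methoxy-1-methyl-4,5,8-trioxo-6-(propan-2-yl)-2-(prop-1-en-2-yl)-1,2,3,4,5,8-hexahydronaphthalen-1-yl]propanoic acid
Conditions: (NH4)2Ce(NO3)6 (2.5 equiv), MeCN–H2O, 0 °C
Reagents that add atoms: water O
Why: Oxidative demethylation of the para-related C11 and C14 methoxy groups by (NH4)2Ce(NO3)6 (arene radical cation, ipso attack of water, loss of methanol) should give the para-quinone and leave the C12 methoxy group in place.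

Step 19
Reactants: 27 3-[(1S,2S)-7-methoxy-1-methyl-4,5,8-trioxo-6-(propan-2-yl)-2-(prop-1-en-2-yl)-1,2,3,4,5,8-hexahydronaphthalen-1-yl]propanoic acid
Product: 28 3-[(1S,2S)-5,8-dihydroxy-7-methoxy-1-methyl-4-oxo-6-(propan-2-yl)-2-(prop-1-en-2-yl)-1,2,3,4-tetrahydronaphthalen-1-yl]propanoic acid (CNP0249049.1)
Conditions: Na2S2O4, EtOAc–H2O, rt, argon
Reagents that add atoms: none
Why: Dithionite reduction of the quinone to the hydroquinone touches neither the ketone, the alkene nor the acid, and the C14 hydroxyl is then hydrogen-bonded to the C7 carbonyl.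

Compound list
1 | 1,3-dimethoxybenzene | COc1cccc(OC)c1 | starting material
2 | 2,6-dimethoxyphenyllithium | [Li]c1c(OC)cccc1OC | intermediate (not isolated)
3 | 2-(2,6-dimethoxyphenyl)propan-2-ol | COc1cccc(OC)c1C(C)(C)O | intermediate
4 | 1,3-dimethoxy-2-(propan-2-yl)benzene | COc1cccc(OC)c1C(C)C | intermediate
5 | 1,5-dibromo-2,4-dimethoxy-3-(propan-2-yl)benzene | COc1c(Br)cc(Br)c(OC)c1C(C)C | intermediate
6 | [5-bromo-2,4-dimethoxy-3-(propan-2-yl)phenyl]lithium | [Li]c1cc(Br)c(OC)c(C(C)C)c1OC | intermediate (not isolated)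
7 | dimethyl [5-bromo-2,4-dimethoxy-3-(propan-2-yl)phenyl]boronate | COB(OC)c1cc(Br)c(OC)c(C(C)C)c1OC | intermediate (not isolated)
8 | 5-bromo-2,4-dimethoxy-3-(propan-2-yl)phenol | COc1c(O)cc(Br)c(OC)c1C(C)C | intermediate
9 | pent-4-yn-1-ol | C#CCCCO | starting material
10 | tert-butyl(dimethyl)(pent-4-yn-1-yloxy)silane | C#CCCCO[Si](C)(C)C(C)(C)C | intermediate
11 | [(1E)-5-{[tert-butyl(dimethyl)silyl]oxy}-2-methylpent-1-en-1-yl]dimethylalumane | C[Al](C)/C=C(\C)CCCO[Si](C)(C)C(C)(C)C | intermediate (not isolated)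
12 | lithium butyl[(1E)-5-{[tert-butyl(dimethyl)silyl]oxy}-2-methylpent-1-en-1-yl]dimethylaluminate | [Li+].CCCC[Al-](C)(C)/C=C(\C)CCCO[Si](C)(C)C(C)(C)C | intermediate (not isolated)
13 | rac-(3E)-7-{[tert-butyl(dimethyl)silyl]oxy}-4-methylhept-3-en-2-ol | CC(O)/C=C(\C)CCCO[Si](C)(C)C(C)(C)C | intermediate
14 | (2S,3E)-7-{[tert-butyl(dimethyl)silyl]oxy}-4-methylhept-3-en-2-ol | C[C@H](O)/C=C(\C)CCCO[Si](C)(C)C(C)(C)C | intermediate
15 | 1-bromo-5-{[(2R,3E)-7-{[tert-butyl(dimethyl)silyl]oxy}-4-methylhept-3-en-2-yl]oxy}-2,4-dimethoxy-3-(propan-2-yl)benzene | COc1c(O[C@H](C)/C=C(\C)CCCO[Si](C)(C)C(C)(C)C)cc(Br)c(OC)c1C(C)C | intermediate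
16 | 3-bromo-2-[(2E,4S)-7-{[tert-butyl(dimethyl)silyl]oxy}-4-methylhept-2-en-4-yl]-4,6-dimethoxy-5-(propan-2-yl)phenol | C/C=C/[C@](C)(CCCO[Si](C)(C)C(C)(C)C)c1c(O)c(OC)c(C(C)C)c(OC)c1Br | intermediate
17 | 1-bromo-2-[(2E,4S)-7-{[tert-butyl(dimethyl)silyl]oxy}-4-methylhept-2-en-4-yl]-3,4,6-trimethoxy-5-(propan-2-yl)benzene | C/C=C/[C@](C)(CCCO[Si](C)(C)C(C)(C)C)c1c(OC)c(OC)c(C(C)C)c(OC)c1Br | intermediate
18 | {2-[(2E,4S)-7-{[tert-butyl(dimethyl)silyl]oxy}-4-methylhept-2-en-4-yl]-3,4,6-trimethoxy-5-(propan-2-yl)phenyl}lithium | C/C=C/[C@](C)(CCCO[Si](C)(C)C(C)(C)C)c1c(OC)c(OC)c(C(C)C)c(OC)c1[Li] | intermediate (not isolated)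
19 | 2-[(2E,4S)-7-{[tert-butyl(dimethyl)silyl]oxy}-4-methylhept-2-en-4-yl]-3,4,6-trimethoxy-5-(propan-2-yl)benzoic acid | C/C=C/[C@](C)(CCCO[Si](C)(C)C(C)(C)C)c1c(OC)c(OC)c(C(C)C)c(OC)c1C(=O)O | intermediate
20 | 2-methylprop-2-en-1-yl 2-[(2E,4S)-7-{[tert-butyl(dimethyl)silyl]oxy}-4-methylhept-2-en-4-yl]-3,4,6-trimethoxy-5-(propan-2-yl)benzoate | C/C=C/[C@](C)(CCCO[Si](C)(C)C(C)(C)C)c1c(OC)c(OC)c(C(C)C)c(OC)c1C(=O)OCC(C)=C | intermediate
21 | (4Z,6S)-6-(3-{[tert-butyl(dimethyl)silyl]oxy}propyl)-7,8,10-trimethoxy-4,6-dimethyl-9-(propan-2-yl)-3,6-dihydro-1H-2-benzoxocin-1-one | O=C1OC/C(C)=C\[C@](C)(CCCO[Si](C)(C)C(C)(C)C)c2c(OC)c(OC)c(C(C)C)c(OC)c21 | intermediate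
22 | tert-butyl(dimethyl){3-[(4Z,6S)-7,8,10-trimethoxy-4,6-dimethyl-1-methylidene-9-(propan-2-yl)-3,6-dihydro-1H-2-benzoxocin-6-yl]propoxy}silane | C=C1OC/C(C)=C\[C@](C)(CCCO[Si](C)(C)C(C)(C)C)c2c(OC)c(OC)c(C(C)C)c(OC)c21 | intermediate (precursor of the key step)
23 | (3S,4S)-4-(3-{[tert-butyl(dimethyl)silyl]oxy}propyl)-5,6,8-trimethoxy-4-methyl-7-(propan-2-yl)-3-(prop-1-en-2-yl)-3,4-dihydronaphthalen-1(2H)-one | C=C(C)[C@@H]1CC(=O)c2c(OC)c(C(C)C)c(OC)c(OC)c2[C@@]1(C)CCCO[Si](C)(C)C(C)(C)C | intermediate (product of the key step)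
24 | (3S,4S)-4-(3-hydroxypropyl)-5,6,8-trimethoxy-4-methyl-7-(propan-2-yl)-3-(prop-1-en-2-yl)-3,4-dihydronaphthalen-1(2H)-one | C=C(C)[C@@H]1CC(=O)c2c(OC)c(C(C)C)c(OC)c(OC)c2[C@@]1(C)CCCO | intermediate
25 | 3-[(1S,2S)-5,7,8-trimethoxy-1-methyl-4-oxo-6-(propan-2-yl)-2-(prop-1-en-2-yl)-1,2,3,4-tetrahydronaphthalen-1-yl]propanal | C=C(C)[C@@H]1CC(=O)c2c(OC)c(C(C)C)c(OC)c(OC)c2[C@@]1(C)CCC=O | intermediate (not isolated)
26 | 3-[(1S,2S)-5,7,8-trimethoxy-1-methyl-4-oxo-6-(propan-2-yl)-2-(prop-1-en-2-yl)-1,2,3,4-tetrahydronaphthalen-1-yl]propanoic acid | C=C(C)[C@@H]1CC(=O)c2c(OC)c(C(C)C)c(OC)c(OC)c2[C@@]1(C)CCC(=O)O | intermediate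
27 | 3-[(1S,2S)-7-methoxy-1-methyl-4,5,8-trioxo-6-(propan-2-yl)-2-(prop-1-en-2-yl)-1,2,3,4,5,8-hexahydronaphthalen-1-yl]propanoic acid | C=C(C)[C@@H]1CC(=O)C2=C(C(=O)C(OC)=C(C(C)C)C2=O)[C@@]1(C)CCC(=O)O | intermediate
28 | 3-[(1S,2S)-5,8-dihydroxy-7-methoxy-1-methyl-4-oxo-6-(propan-2-yl)-2-(prop-1-en-2-yl)-1,2,3,4-tetrahydronaphthalen-1-yl]propanoic acid (CNP0249049.1) | C=C(C)[C@@H]1CC(=O)c2c(O)c(C(C)C)c(OC)c(O)c2[C@@]1(C)CCC(=O)O | target

Total step count: 19. Longest linear sequence: 16 steps (steps 1–4, then 8–19); the side branch (steps 5–7) joins at step 8.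

Steps most likely to fail

Step 15 (key step). The risks are heterolysis of the allylic C–O bond (ion-pair recombination in the [1,3] sense, or elimination) instead of the concerted shift, hydrolysis of the enol ether before it rearranges, and weak facial discrimination at C5. The fallback sets out from lactone 21 and forms the same C5–C6 bond by polar chemistry. MeLi (1.05 equiv, THF, −78 °C) should open the lactone to the hydroxy methyl ketone F1, and ClCO2Me with pyridine converts its allylic alcohol into the allylic methyl carbonate F2. Deprotonation of the methyl ketone with LiN(SiMe3)2 and addition of Pd(PPh3)4 (cat., THF, 0 °C → rt) should then give an intramolecular Tsuji–Trost allylic alkylation. The C6 enolate carbon attacks the C5 terminus of the allyl–palladium unit, six-membered ring closure being preferred over eight, and this releases the isopropenyl group. The route is rejoined at tetralone 23.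

Step 13. The risk is slow loading of the catalyst on two hindered alkenes (a 1,1-disubstituted one and a propenyl group on a quaternary carbon), so that intermolecular metathesis or alkene migration outruns closure of the eight-membered ring. The fallback sets out from bromide 17, builds the (Z)-alkene by olefination and closes the ring at the ester oxygen. OsO4 (cat.), NaIO4 and 2,6-lutidine in dioxane–H2O should cleave the propenyl group to the aldehyde F3. Ando olefination with ethyl 2-[bis(2-methylphenoxy)phosphoryl]propanoate (NaH, THF, −78 °C) should give the (Z)-enoate F4, which i-Bu2AlH (CH2Cl2, −78 °C) reduces to the (Z)-allylic alcohol F5. Treatment with t-BuLi (3.1 equiv, THF, −78 °C; alkoxide formation, then bromine–lithium exchange) followed by CO2 should give the hydroxy acid F6. Mitsunobu lactonisation (PPh3, DIAD, toluene, high dilution; carboxylate SN2 at the primary allylic carbon) then closes the ring and re-enters the route at lactone 21.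

Step 9. The risk is thermal heterolysis of the secondary allylic aryl ether, giving either fragmentation to phenol 8 and a diene or ion-pair return with loss of stereochemical fidelity, in competition with the slow creation of a quaternary carbon next to bromine. The fallback sets out from phenol 8 and alcohol 14 and replaces the sigmatropic shift by a copper-mediated allylic substitution. NIS (MeCN, 0 °C) should iodinate the only free ring position to give the iodophenol F7, and MeI with K2CO3 gives the iodo trimethoxyarene F8. Alcohol 14 is esterified with retention (pyridine-2-carboxylic acid, DCC, DMAP) to the allylic picolinate F9. Selective iodine–magnesium exchange on F8 (i-PrMgCl·LiCl, THF, −40 °C) gives the arylmagnesium chloride F10, which with CuBr·SMe2 should displace the picolinate of F9 in an anti-SN2' sense at the methyl-bearing alkene carbon. Retention in the ester followed by anti attack gives the same (S)-C10 and (E)-propenyl group as inversion followed by the suprafacial shift, and the route is rejoined at bromide 17.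

Further compounds
F1 | step 15 | 1-{2-[(2Z,4S)-7-{[tert-butyl(dimethyl)silyl]oxy}-1-hydroxy-2,4-dimethylhept-2-en-4-yl]-3,4,6-trimethoxy-5-(propan-2-yl)phenyl}ethan-1-one | OC/C(C)=C\[C@](C)(CCCO[Si](C)(C)C(C)(C)C)c1c(OC)c(OC)c(C(C)C)c(OC)c1C(C)=O
F2 | step 15 | (2Z,4S)-4-[2-acetyl-3,5,6-trimethoxy-4-(propan-2-yl)phenyl]-7-{[tert-butyl(dimethyl)silyl]oxy}-2,4-dimethylhept-2-en-1-yl methyl carbonate | COC(=O)OC/C(C)=C\[C@](C)(CCCO[Si](C)(C)C(C)(C)C)c1c(OC)c(OC)c(C(C)C)c(OC)c1C(C)=O
F3 | step 13 | (2R)-2-[2-bromo-3,5,6-trimethoxy-4-(propan-2-yl)phenyl]-5-{[tert-butyl(dimethyl)silyl]oxy}-2-methylpentanal | O=C[C@](C)(CCCO[Si](C)(C)C(C)(C)C)c1c(OC)c(OC)c(C(C)C)c(OC)c1Br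
F4 | step 13 | ethyl (2Z,4S)-4-[2-bromo-3,5,6-trimethoxy-4-(propan-2-yl)phenyl]-7-{[tert-butyl(dimethyl)silyl]oxy}-2,4-dimethylhept-2-enoate | CCOC(=O)/C(C)=C\[C@](C)(CCCO[Si](C)(C)C(C)(C)C)c1c(OC)c(OC)c(C(C)C)c(OC)c1Br
F5 | step 13 | (2Z,4S)-4-[2-bromo-3,5,6-trimethoxy-4-(propan-2-yl)phenyl]-7-{[tert-butyl(dimethyl)silyl]oxy}-2,4-dimethylhept-2-en-1-ol | OC/C(C)=C\[C@](C)(CCCO[Si](C)(C)C(C)(C)C)c1c(OC)c(OC)c(C(C)C)c(OC)c1Br
F6 | step 13 | 2-[(2Z,4S)-7-{[tert-butyl(dimethyl)silyl]oxy}-1-hydroxy-2,4-dimethylhept-2-en-4-yl]-3,4,6-trimethoxy-5-(propan-2-yl)benzoic acid | OC/C(C)=C\[C@](C)(CCCO[Si](C)(C)C(C)(C)C)c1c(OC)c(OC)c(C(C)C)c(OC)c1C(=O)O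
F7 | step 9 | 3-bromo-2-iodo-4,6-dimethoxy-5-(propan-2-yl)phenol | COc1c(O)c(I)c(Br)c(OC)c1C(C)C
F8 | step 9 | 1-bromo-2-iodo-3,4,6-trimethoxy-5-(propan-2-yl)benzene | COc1c(OC)c(I)c(Br)c(OC)c1C(C)C
F9 | step 9 | (2S,3E)-7-{[tert-butyl(dimethyl)silyl]oxy}-4-methylhept-3-en-2-yl pyridine-2-carboxylate | O=C(O[C@@H](C)/C=C(\C)CCCO[Si](C)(C)C(C)(C)C)c1ccccn1
F10 | step 9 | [2-bromo-3,5,6-trimethoxy-4-(propan-2-yl)phenyl]magnesium chloride | COc1c(OC)c([Mg]Cl)c(Br)c(OC)c1C(C)C
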